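**Plan**
1. Retrosynthetic cuts, in order: C6–C7 (ketone carbon to its CH2 neighbour, the ring-closing bond); lactone carbonyl C18 (CO insertion at C4); C2–C3 (acetylide on a Weinreb amide); C1–C14 (syn-aldol); C10=C11 (cross-metathesis).
2. Forward: the C7–C14 chain is joined by cross-metathesis, C1/C2 are added by aldol and C3–C6 by an alkyne. The butenolide ring is formed first (trans-hydroalumination/iodination, then carbonylative lactonisation) and the 14-membered carbocycle last.
3. Enabling feature: C6 is a ketone carbon flanked by two CH2 groups. C5 hangs on the α-carbon C4 of the butenolide ring, and C7 is a primary, non-stereogenic carbon next to the C8 methyl centre. C6–C7 is therefore an acyl–primary-alkyl bond that can be made from two electrophiles (S-2-pyridyl thioester at C6, iodide at C7) under neutral reductive nickel catalysis. The base-labile butenolide, the acetate and the free tertiary allylic alcohol can then already be in place, so ring closure should give the target itself.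
4. Stereochemistry: C12 from (S)-citramalic acid; C8 from an Evans allylation; C1 and C14 from an Evans syn-aldol; C2 from a 1,3-syn reduction directed by the C14 hydroxyl; 10E from the cross-metathesis.

Key step: step 23

Remark: cembrane-type locants are used throughout (C1 = CH–iPr, C2 = lactone CH–O, C3=C4 = butenolide alkene, C18 = lactone C=O, C5 = CH2, C6 = ketone, C7 = CH2, C8 = CH–Me, C10=C11 = E-alkene, C12 = C(Me)OH, C14 = CH–OAc).

**Route**

Step 1
Reactants: 1 (S)-citramalic acid
Product: 2 2-[(4S)-2,2,4-trimethyl-5-oxo-1,3-dioxolan-4-yl]acetic acid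
Conditions: 2,2-dimethoxypropane, PPTS (cat.), CH2Cl2, rt
Reagents that add atoms: 2,2-dimethoxypropane, COC(C)(C)OC
Why: Dioxolanone (acetonide) formation ties up the tertiary hydroxyl and its neighbouring carboxyl (future C12–OH and C11) and leaves the CH2CO2H arm (C13–C14) free, with the C12 centre taken unchanged from the chiral pool.

Step 2
Reactants: 2 2-[(4S)-2,2,4-trimethyl-5-oxo-1,3-dioxolan-4-yl]acetic acid
Product: 4 (3S)-3-hydroxy-3-methyloxolan-2-one, via hydroxyethyl dioxolanone 3 (not isolated)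
Conditions: BH3·SMe2, THF, 0 °C to rt; MeOH; then TsOH·H2O (cat.), CH2Cl2, rt
Reagents that add atoms: none
Why: Borane reduces the free carboxylic acid chemoselectively beside the dioxolanone, and acid-catalysed translactonisation of the primary alcohol expels acetone to give the γ-lactone.

Step 3
Reactants: 4 (3S)-3-hydroxy-3-methyloxolan-2-one
Product: 5 (3S)-3-methyloxolane-2,3-diol (anomer mixture)
Conditions: DIBAL-H (2.3 equiv), CH2Cl2, −78 °C; Rochelle salt
Reagents that add atoms: none
Why: Partial reduction of a lactone to the lactol at low temperature, the first equivalent being consumed by the free hydroxyl.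

Step 4
Reactants: 5 (3S)-3-methyloxolane-2,3-diol
Product: 6 (3S)-3-methylpent-4-ene-1,3-diol
Conditions: Ph3PCH3Br, KOt-Bu, THF, 0 °C to rt
Reagents that add atoms: methyltriphenylphosphonium bromide, C[P+](c1ccccc1)(c1ccccc1)c1ccccc1.[Br-]
Why: Wittig methylenation of the open hydroxy-aldehyde form of the lactol turns C11 into the vinyl group of a tertiary allylic alcohol without touching the quaternary C12 centre.

Step 5
Reactants: 7 (4R)-4-benzyl-3-propanoyl-1,3-oxazolidin-2-one; 8 allyl iodide
Product: 10 (4R)-4-benzyl-3-[(2S)-2-methylpent-4-enoyl]-1,3-oxazolidin-2-one, via sodium Z-enolate 9 (not isolated)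
Conditions: NaHMDS, THF, −78 °C; then 8, −78 to −40 °C
Reagents that add atoms: none
Why: Evans asymmetric alkylation, in which the chelated Z-enolate is allylated on the face opposite the benzyl group, sets the future C8 methyl centre as S.

Step 6
Reactants: 10 (4R)-4-benzyl-3-[(2S)-2-methylpent-4-enoyl]-1,3-oxazolidin-2-one
Product: 11 (2S)-2-methylpent-4-en-1-ol
Conditions: LiBH4, Et2O, MeOH (1 equiv), 0 °C
Reagents that add atoms: none
Why: Reductive removal of the auxiliary gives the primary alcohol without epimerisation and returns the oxazolidinone.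

Step 7
Reactants: 11 (2S)-2-methylpent-4-en-1-ol
Product: 12 (4S)-5-chloro-4-methylpent-1-ene
Conditions: N-chlorosuccinimide, PPh3, CH2Cl2, 0 °C to rt
Reagents that add atoms: N-chlorosuccinimide, O=C1CCC(=O)N1Cl
Why: Appel-type chlorination at the primary carbon (the stereocentre is untouched) installs C7 as a robust chloride that needs no protecting group and later becomes the iodide.

Step 8
Reactants: 6 (3S)-3-methylpent-4-ene-1,3-diol; 12 (4S)-5-chloro-4-methylpent-1-ene
Product: 13 (3S,4E,7S)-8-chloro-3,7-dimethyloct-4-ene-1,3-diol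
Conditions: Hoveyda–Grubbs II (5 mol %), 12 (3 equiv), CH2Cl2, 40 °C
Reagents that add atoms: none
Why: Olefin cross-metathesis between a hindered tertiary allylic alcohol and an unhindered terminal alkene should be selective for the cross product and, for steric reasons, for the E-alkene (C10=C11).

Step 9
Reactants: 13 (3S,4E,7S)-8-chloro-3,7-dimethyloct-4-ene-1,3-diol
Product: 14 (3S,4E,7S)-8-chloro-3,7-dimethyl-1,3-bis(triethylsilyloxy)oct-4-ene
Conditions: TESOTf, 2,6-lutidine, CH2Cl2, −78 to 0 °C
Reagents that add atoms: triethylsilyl trifluoromethanesulfonate, CC[Si](CC)(CC)OS(=O)(=O)C(F)(F)F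
Why: Silyl triflate silylates both the primary and the hindered tertiary hydroxyl.

Step 10
Reactants: 14 (3S,4E,7S)-8-chloro-3,7-dimethyl-1,3-bis(triethylsilyloxy)oct-4-ene
Product: 15 (3S,4E,7S)-8-chloro-3,7-dimethyl-3-(triethylsilyloxy)oct-4-enal
Conditions: (COCl)2, DMSO, CH2Cl2, −78 to −30 °C; Et3N, to 0 °C
Reagents that add atoms: none
Why: Swern conditions cleave and oxidise a primary triethylsilyl ether directly to the aldehyde while the tertiary silyl ether survives, giving the C14 aldehyde in one operation.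

Step 11
Reactants: 16 (4R)-4-benzyl-1,3-oxazolidin-2-one; 17 3-methylbutanoyl chloride
Product: 19 (4R)-4-benzyl-3-(3-methylbutanoyl)-1,3-oxazolidin-2-one, via lithium oxazolidinide 18 (not isolated)
Conditions: n-BuLi, THF, −78 °C; then 17, −78 to 0 °C
Reagents that add atoms: none
Why: Standard N-acylation of the lithiated Evans auxiliary.

Step 12
Reactants: 19 (4R)-4-benzyl-3-(3-methylbutanoyl)-1,3-oxazolidin-2-one; 15 (3S,4E,7S)-8-chloro-3,7-dimethyl-3-(triethylsilyloxy)oct-4-enal
Product: 21 (4R)-4-benzyl-3-[(2R,3S,5S,6E,9S)-10-chloro-3-hydroxy-5,9-dimethyl-2-(propan-2-yl)-5-(triethylsilyloxy)dec-6-enoyl]-1,3-oxazolidin-2-one, via Z-boron enolate 20 (not isolated)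
Conditions: Bu2BOTf, i-Pr2NEt, CH2Cl2, 0 °C; then 15, −78 to 0 °C; pH 7 buffer, MeOH, H2O2
Reagents that add atoms: none
Why: Evans syn-aldol through the Z-boron enolate and a Zimmerman–Traxler chair, in which the (R)-benzyl auxiliary fixes C1 (R, isopropyl) and C14 (S, carbinol) in the required syn relationship under reagent control.

Step 13
Reactants: 21 (aldol adduct)
Product: 22 (2R,3S,5S,6E,9S)-10-chloro-3-hydroxy-N-methoxy-N,5,9-trimethyl-2-(propan-2-yl)-5-(triethylsilyloxy)dec-6-enamide
Conditions: MeNHOMe·HCl, AlMe3, CH2Cl2, −20 to 0 °C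
Reagents that add atoms: N,O-dimethylhydroxylamine hydrochloride, CNOC.Cl
Why: Aluminium-amide transamination of a β-hydroxy acyl oxazolidinone, assisted by the free β-hydroxyl, gives the Weinreb amide and releases the auxiliary without epimerising C1.

Step 14
Reactants: 22 (Weinreb amide); 23 tert-butyl(but-3-yn-1-yloxy)dimethylsilane
Product: 25 (6R,7S,9S,10E,13S)-1-(tert-butyldimethylsilyloxy)-14-chloro-7-hydroxy-9,13-dimethyl-6-(propan-2-yl)-9-(triethylsilyloxy)tetradec-10-en-3-yn-5-one, via lithium acetylide 24 (not isolated)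
Conditions: 23 (3.5 equiv), n-BuLi (3.3 equiv), THF, −78 °C; then 22, −78 to −20 °C; aq. NH4Cl at −20 °C
Reagents that add atoms: none
Why: Acetylide addition to a Weinreb amide stops at the ketone through the chelated tetrahedral intermediate (the first equivalent deprotonates the C14 hydroxyl) and brings in C3–C6 as the ynone.

Step 15
Reactants: 25 (β-hydroxy ynone)
Product: 27 (5S,6R,7S,9S,10E,13S)-1-(tert-butyldimethylsilyloxy)-14-chloro-9,13-dimethyl-6-(propan-2-yl)-9-(triethylsilyloxy)tetradec-10-en-3-yne-5,7-diol, via diethylborinate 26 (not isolated)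
Conditions: Et2BOMe, THF/MeOH 4:1, −78 °C; NaBH4; AcOH, then MeOH co-evaporation
Reagents that add atoms: none
Why: Narasaka–Prasad reduction, in which external hydride attacks the boron-chelated half-chair axially, should give the 1,3-syn diol and so sets C2 from the C14 hydroxyl.

Step 16
Reactants: 27 (syn-diol)
Product: 29 (3Z,5S,6R,7S,9S,10E,13S)-1-(tert-butyldimethylsilyloxy)-14-chloro-3-iodo-9,13-dimethyl-6-(propan-2-yl)-9-(triethylsilyloxy)tetradeca-3,10-diene-5,7-diol, via cyclic alkenylaluminate 28 (not isolated)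
Conditions: Red-Al (5 equiv), THF, 0 °C to rt; then I2, −78 to 0 °C
Reagents that add atoms: iodine, II
Why: Hydroxyl-directed trans-hydroalumination of the propargylic alcohol delivers hydride to C3 and aluminium to the distal carbon C4, and iodinolysis with retention gives the Z-iodoalkene in which C2–OH and iodine are cis.

Step 17
Reactants: 29 (Z-iodoalkene diol)
Product: 30 (5R)-3-[2-(tert-butyldimethylsilyloxy)ethyl]-5-[(3R,4S,6S,7E,10S)-11-chloro-4-hydroxy-2,6,10-trimethyl-6-(triethylsilyloxy)undec-7-en-3-yl]furan-2(5H)-one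
Conditions: PdCl2(PPh3)2 (5 mol %), K2CO3, CO (1 atm), THF, 45 °C
Reagents that add atoms: carbon monoxide, [C-]#[O+]
Why: Palladium-catalysed carbonylative lactonisation of a Z-γ-hydroxy vinyl iodide closes the butenolide (5-exo capture of the acyl-palladium by the C2 hydroxyl, far faster than seven-ring closure by the C14 hydroxyl) and leaves C14–OH free.

Step 18
Reactants: 30 (butenolide alcohol)
Product: 31 (3R,4S,6S,7E,10S)-3-[(2R)-4-[2-(tert-butyldimethylsilyloxy)ethyl]-5-oxo-2,5-dihydrofuran-2-yl]-11-chloro-2,6,10-trimethyl-6-(triethylsilyloxy)undec-7-en-4-yl acetate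
Conditions: Ac2O, pyridine, DMAP (cat.), CH2Cl2, 0 °C to rt
Reagents that add atoms: acetic anhydride, CC(=O)OC(C)=O
Why: Acetylation of the only free hydroxyl under mild amine conditions that should not enolise the butenolide γ-position (C2).

Step 19
Reactants: 31 (chloro acetate)
Product: 32 (3R,4S,6S,7E,10S)-3-[(2R)-4-[2-(tert-butyldimethylsilyloxy)ethyl]-5-oxo-2,5-dihydrofuran-2-yl]-11-iodo-2,6,10-trimethyl-6-(triethylsilyloxy)undec-7-en-4-yl acetate
Conditions: NaI (10 equiv), butan-2-one, 80 °C
Reagents that add atoms: sodium iodide, [Na+].[I-]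
Why: Finkelstein exchange at the primary C7 carbon (slowed but not blocked by β-branching) under neutral conditions that all other groups tolerate.

Step 20
Reactants: 32 (iodo acetate)
Product: 33 (3R,4S,6S,7E,10S)-6-hydroxy-3-[(2R)-4-(2-hydroxyethyl)-5-oxo-2,5-dihydrofuran-2-yl]-11-iodo-2,6,10-trimethylundec-7-en-4-yl acetate
Conditions: HF·pyridine, pyridine, THF, 0 °C to rt
Reagents that add atoms: none
Why: Buffered fluoride cleaves the primary TBS and tertiary TES ethers together without basic conditions that would endanger the butenolide, the acetate or the iodide.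

Step 21
Reactants: 33 (iodo diol)
Product: 35 2-[(5R)-5-[(3R,4S,6S,7E,10S)-4-acetoxy-6-hydroxy-11-iodo-2,6,10-trimethylundec-7-en-3-yl]-2-oxo-2,5-dihydrofuran-3-yl]acetic acid, via aldehyde 34 (not isolated)
Conditions: TEMPO (0.3 equiv), PhI(OAc)2 (2.5 equiv), MeCN/H2O 1:1, rt
Reagents that add atoms: water, O
Why: Oxoammonium oxidation is selective for the primary alcohol over the tertiary one and takes the labile β,γ-unsaturated aldehyde on to the acid in the same pot through its hydrate.

Step 22
Reactants: 35 (iodo acid)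
Product: 36 S-pyridin-2-yl 2-[(5R)-5-[(3R,4S,6S,7E,10S)-4-acetoxy-6-hydroxy-11-iodo-2,6,10-trimethylundec-7-en-3-yl]-2-oxo-2,5-dihydrofuran-3-yl]ethanethioate
Conditions: 2,2'-dipyridyl disulfide, PPh3, CH2Cl2, rt; rapid filtration through silica
Reagents that add atoms: 2,2'-dipyridyl disulfide, c1ccc(SSc2ccccn2)nc1
Why: Mukaiyama redox condensation makes the 2-pyridyl thioester without base, so the acidic C5 methylene is not enolised, and the phosphine is consumed by the disulfide much faster than by the hindered iodide.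

Step 23
Reactants: 36 (iodo S-2-pyridyl thioester)
Product: 37 CNP0200490.2 (C1 R, C2 R, C8 S, C12 S, C14 S, 10E)
Conditions: NiBr2·glyme (0.5 equiv), 4,4'-di-tert-butyl-2,2'-bipyridine (0.5 equiv), Zn dust (10 equiv), DMA/THF, 25 °C, 36 added by syringe pump over 12 h to 1 mM
Reagents that add atoms: none
Why: Proposed new method: Ni(0), generated by zinc, should insert into the C6 acyl–S bond of the 2-pyridyl thioester (N,S-chelation makes it the only acyl derivative that reacts), while Ni(I) abstracts iodine from C7 to give a primary radical that is captured by the tethered acyl–Ni(II) and released by reductive elimination from Ni(III), zinc closing the cycle. The closest known reaction type is the intermolecular nickel-catalysed reductive ketone synthesis from S-2-pyridyl thioesters (or acid chlorides) and primary alkyl iodides; new here is its use under high dilution to close a ring. The 14-membered carbocycle is closed end to end by acyl–alkyl coupling at nickel and not by radical attack on a π bond, so Baldwin's rules do not apply, and the preformed butenolide becomes the bridging ring of the bicycle. No stereocentre is formed, since C7 is a CH2 and the neighbouring C8 centre, β to the radical, cannot epimerise. The step needs cyclisation over oligomerisation and chemoselectivity for the thioester over lactone, acetate and the doubly activated C5 methylene; slow addition, the conformational bias from the E-alkene, the quaternary C12 and the planar butenolide, and the neutral base-free medium should secure both. The C7 radical has no fast intramolecular escape (attack on C10=C11 would be 4-exo or 5-endo, attack on the butenolide an 11-membered transannular closure), and room temperature should disfavour decarbonylation of the allyl-type acyl-nickel.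

**Compound list**
1 | (S)-citramalic acid | OC(=O)C[C@](C)(O)C(=O)O | starting material
2 | 2-[(4S)-2,2,4-trimethyl-5-oxo-1,3-dioxolan-4-yl]acetic acid | OC(=O)C[C@]1(C)OC(C)(C)OC1=O | intermediate
3 | (5S)-5-(2-hydroxyethyl)-2,2,5-trimethyl-1,3-dioxolan-4-one (formed in situ) | OCC[C@]1(C)OC(C)(C)OC1=O | intermediate
4 | (3S)-3-hydroxy-3-methyloxolan-2-one | C[C@]1(O)CCOC1=O | intermediate
5 | (3S)-3-methyloxolane-2,3-diol | C[C@]1(O)CCOC1O | intermediate
6 | (3S)-3-methylpent-4-ene-1,3-diol | C=C[C@@](C)(O)CCO | intermediate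
7 | (4R)-4-benzyl-3-propanoyl-1,3-oxazolidin-2-one | CCC(=O)N1[C@H](Cc2ccccc2)COC1=O | starting material
8 | allyl iodide | C=CCI | starting material
9 | sodium (Z)-enolate of 7 (formed in situ) | C/C=C(\[O-])N1[C@H](Cc2ccccc2)COC1=O.[Na+] | intermediate
10 | (4R)-4-benzyl-3-[(2S)-2-methylpent-4-enoyl]-1,3-oxazolidin-2-one | C=CC[C@H](C)C(=O)N1[C@H](Cc2ccccc2)COC1=O | intermediate
11 | (2S)-2-methylpent-4-en-1-ol | C=CC[C@H](C)CO | intermediate
12 | (4S)-5-chloro-4-methylpent-1-ene | C=CC[C@H](C)CCl | intermediate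
13 | (3S,4E,7S)-8-chloro-3,7-dimethyloct-4-ene-1,3-diol | OCC[C@](C)(O)/C=C/C[C@H](C)CCl | intermediate
14 | (3S,4E,7S)-8-chloro-3,7-dimethyl-1,3-bis(triethylsilyloxy)oct-4-ene | CC[Si](CC)(CC)OCC[C@](C)(O[Si](CC)(CC)CC)/C=C/C[C@H](C)CCl | intermediate
15 | (3S,4E,7S)-8-chloro-3,7-dimethyl-3-(triethylsilyloxy)oct-4-enal | O=CC[C@](C)(O[Si](CC)(CC)CC)/C=C/C[C@H](C)CCl | intermediate
16 | (4R)-4-benzyl-1,3-oxazolidin-2-one | O=C1N[C@H](Cc2ccccc2)CO1 | starting material
17 | 3-methylbutanoyl chloride | CC(C)CC(Cl)=O | starting material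
18 | lithium salt of 16 (formed in situ) | [Li+].O=C1[N-][C@H](Cc2ccccc2)CO1 | intermediate
19 | (4R)-4-benzyl-3-(3-methylbutanoyl)-1,3-oxazolidin-2-one | CC(C)CC(=O)N1[C@H](Cc2ccccc2)COC1=O | intermediate
20 | (Z)-dibutylboron enolate of 19 (formed in situ) | CC(C)/C=C(\OB(CCCC)CCCC)N1[C@H](Cc2ccccc2)COC1=O | intermediate
21 | (4R)-4-benzyl-3-[(2R,3S,5S,6E,9S)-10-chloro-3-hydroxy-5,9-dimethyl-2-(propan-2-yl)-5-(triethylsilyloxy)dec-6-enoyl]-1,3-oxazolidin-2-one | O[C@@H](C[C@](C)(O[Si](CC)(CC)CC)/C=C/C[C@H](C)CCl)[C@H](C(=O)N1[C@H](Cc2ccccc2)COC1=O)C(C)C | intermediate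
22 | (2R,3S,5S,6E,9S)-10-chloro-3-hydroxy-N-methoxy-N,5,9-trimethyl-2-(propan-2-yl)-5-(triethylsilyloxy)dec-6-enamide | O[C@@H](C[C@](C)(O[Si](CC)(CC)CC)/C=C/C[C@H](C)CCl)[C@H](C(=O)N(C)OC)C(C)C | intermediate
23 | tert-butyl(but-3-yn-1-yloxy)dimethylsilane | C#CCCO[Si](C)(C)C(C)(C)C | starting material
24 | lithium acetylide of 23 (formed in situ) | [Li]C#CCCO[Si](C)(C)C(C)(C)C | intermediate
25 | (6R,7S,9S,10E,13S)-1-(tert-butyldimethylsilyloxy)-14-chloro-7-hydroxy-9,13-dimethyl-6-(propan-2-yl)-9-(triethylsilyloxy)tetradec-10-en-3-yn-5-one | O[C@@H](C[C@](C)(O[Si](CC)(CC)CC)/C=C/C[C@H](C)CCl)[C@H](C(=O)C#CCCO[Si](C)(C)C(C)(C)C)C(C)C | intermediate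
26 | O-diethylboryl derivative of 25 at the C14 oxygen (formed in situ) | CCB(CC)O[C@@H](C[C@](C)(O[Si](CC)(CC)CC)/C=C/C[C@H](C)CCl)[C@H](C(=O)C#CCCO[Si](C)(C)C(C)(C)C)C(C)C | intermediate
27 | (5S,6R,7S,9S,10E,13S)-1-(tert-butyldimethylsilyloxy)-14-chloro-9,13-dimethyl-6-(propan-2-yl)-9-(triethylsilyloxy)tetradec-10-en-3-yne-5,7-diol | O[C@@H](C[C@](C)(O[Si](CC)(CC)CC)/C=C/C[C@H](C)CCl)[C@H]([C@H](O)C#CCCO[Si](C)(C)C(C)(C)C)C(C)C | intermediate
28 | sodium spiro alkenyl(dialkoxy)(2-methoxyethoxy)aluminate of 27, Al on C4 and on both oxygens (formed in situ) | [Na+].CC(C)(C)[Si](C)(C)OCCC1=C[C@H]2O[Al-]1(OCCOC)O[C@@H](C[C@](C)(O[Si](CC)(CC)CC)/C=C/C[C@H](C)CCl)[C@H]2C(C)C | intermediate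
29 | (3Z,5S,6R,7S,9S,10E,13S)-1-(tert-butyldimethylsilyloxy)-14-chloro-3-iodo-9,13-dimethyl-6-(propan-2-yl)-9-(triethylsilyloxy)tetradeca-3,10-diene-5,7-diol | O[C@@H](C[C@](C)(O[Si](CC)(CC)CC)/C=C/C[C@H](C)CCl)[C@H]([C@H](O)/C=C(\I)CCO[Si](C)(C)C(C)(C)C)C(C)C | intermediate
30 | (5R)-3-[2-(tert-butyldimethylsilyloxy)ethyl]-5-[(3R,4S,6S,7E,10S)-11-chloro-4-hydroxy-2,6,10-trimethyl-6-(triethylsilyloxy)undec-7-en-3-yl]furan-2(5H)-one | O[C@@H](C[C@](C)(O[Si](CC)(CC)CC)/C=C/C[C@H](C)CCl)[C@H]([C@H]1C=C(CCO[Si](C)(C)C(C)(C)C)C(=O)O1)C(C)C | intermediate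
31 | (3R,4S,6S,7E,10S)-3-[(2R)-4-[2-(tert-butyldimethylsilyloxy)ethyl]-5-oxo-2,5-dihydrofuran-2-yl]-11-chloro-2,6,10-trimethyl-6-(triethylsilyloxy)undec-7-en-4-yl acetate | CC(=O)O[C@@H](C[C@](C)(O[Si](CC)(CC)CC)/C=C/C[C@H](C)CCl)[C@H]([C@H]1C=C(CCO[Si](C)(C)C(C)(C)C)C(=O)O1)C(C)C | intermediate
32 | 11-iodo analogue of 31 | CC(=O)O[C@@H](C[C@](C)(O[Si](CC)(CC)CC)/C=C/C[C@H](C)CI)[C@H]([C@H]1C=C(CCO[Si](C)(C)C(C)(C)C)C(=O)O1)C(C)C | intermediate
33 | (3R,4S,6S,7E,10S)-6-hydroxy-3-[(2R)-4-(2-hydroxyethyl)-5-oxo-2,5-dihydrofuran-2-yl]-11-iodo-2,6,10-trimethylundec-7-en-4-yl acetate | CC(=O)O[C@@H](C[C@](C)(O)/C=C/C[C@H](C)CI)[C@H]([C@H]1C=C(CCO)C(=O)O1)C(C)C | intermediate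
34 | (3R,4S,6S,7E,10S)-6-hydroxy-11-iodo-2,6,10-trimethyl-3-[(2R)-5-oxo-4-(2-oxoethyl)-2,5-dihydrofuran-2-yl]undec-7-en-4-yl acetate (formed in situ in step 21) | CC(=O)O[C@@H](C[C@](C)(O)/C=C/C[C@H](C)CI)[C@H]([C@H]1C=C(CC=O)C(=O)O1)C(C)C | intermediate
35 | 2-[(5R)-5-[(3R,4S,6S,7E,10S)-4-acetoxy-6-hydroxy-11-iodo-2,6,10-trimethylundec-7-en-3-yl]-2-oxo-2,5-dihydrofuran-3-yl]acetic acid | CC(=O)O[C@@H](C[C@](C)(O)/C=C/C[C@H](C)CI)[C@H]([C@H]1C=C(CC(=O)O)C(=O)O1)C(C)C | intermediate
36 | S-pyridin-2-yl thioester of 35 | CC(=O)O[C@@H](C[C@](C)(O)/C=C/C[C@H](C)CI)[C@H]([C@H]1C=C(CC(=O)Sc2ccccn2)C(=O)O1)C(C)C | intermediate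
37 | CNP0200490.2 | CC(=O)O[C@H]1C[C@](C)(O)/C=C/C[C@H](C)CC(=O)CC2=C[C@@H](OC2=O)[C@@H]1C(C)C | target

**Step count and risks**
Total: 23 steps. Longest linear sequence: 19 steps (steps 1–4, 8–10, 12–23).

Step 23 (bears the label). The tethered C7 radical may be captured by the acyl-nickel of another molecule and give oligomers, may be reduced to the C7–H compound before it meets nickel, or the acyl-nickel may lose CO. The fallback uses known chemistry and closes the same bond at the alcohol oxidation level. It sets out from 33, which is oxidised with Dess–Martin periodinane (NaHCO3, CH2Cl2, 0 °C) to aldehyde 34, this time isolated. The ring is then closed by the cobalt-catalysed alkyl variant of the Nozaki–Hiyama–Kishi reaction (CrCl2, vitamin B12 or cobalt phthalocyanine cat., DMF, 25 °C, slow addition to 2 mM), which tolerates butenolide, acetate and free hydroxyl and should give the macrocyclic C6 carbinol F1 as a mixture of C6 epimers. A second Dess–Martin oxidation removes that stereocentre and comes back to the route at 37.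

Step 14. The lithium β-alkoxide may undergo retro-aldol cleavage, the free β-hydroxy ynone may close to a dihydropyranone by oxa-Michael addition on work-up, or C1 may epimerise. The fallback sets out from 22 and masks the C14 hydroxyl as its 4-methoxybenzyl ether (4-methoxybenzyl trichloroacetimidate, Sc(OTf)3 cat., toluene, 0 °C) to give the PMB-protected Weinreb amide F2. Addition of acetylide 24 gives the PMB-protected ynone F3. C2 is then set by the catalyst instead of the neighbouring hydroxyl: Noyori asymmetric transfer hydrogenation with the (S,S)-TsDPEN ruthenium catalyst in i-PrOH, chosen to deliver the (S)-carbinol, gives the propargylic alcohol F4. DDQ in wet CH2Cl2 removes the PMB group and comes back to the route at 27.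

Step 16. Hydride may displace the primary chloride, may be delivered to the wrong alkyne carbon, or the alkenylaluminate may be protonated before iodination. The fallback sets out from 27 and uses cationic ruthenium-catalysed trans-hydrosilylation ([Cp*Ru(MeCN)3]PF6, BnMe2SiH, acetone, 0 °C), which places silicon on the carbon distal to the propargylic hydroxyl and gives the Z-vinylsilane F5. Iododesilylation with retention (N-iodosuccinimide, hexafluoroisopropanol, 0 °C) comes back to the route at 29.

Further compounds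
F1 | step 23 | macrocyclic C6 alcohol, the 6-hydroxy analogue of 37 (C6 epimer mixture) | CC(=O)O[C@H]1C[C@](C)(O)/C=C/C[C@H](C)CC(O)CC2=C[C@@H](OC2=O)[C@@H]1C(C)C
F2 | step 14 | 3-O-(4-methoxybenzyl) ether of Weinreb amide 22 | COc1ccc(CO[C@@H](C[C@](C)(O[Si](CC)(CC)CC)/C=C/C[C@H](C)CCl)[C@H](C(=O)N(C)OC)C(C)C)cc1
F3 | step 14 | 7-O-(4-methoxybenzyl) ether of ynone 25 | COc1ccc(CO[C@@H](C[C@](C)(O[Si](CC)(CC)CC)/C=C/C[C@H](C)CCl)[C@H](C(=O)C#CCCO[Si](C)(C)C(C)(C)C)C(C)C)cc1
F4 | step 14 | 7-O-(4-methoxybenzyl) ether of diol 27 with free (5S)-propargylic hydroxyl | COc1ccc(CO[C@@H](C[C@](C)(O[Si](CC)(CC)CC)/C=C/C[C@H](C)CCl)[C@H]([C@H](O)C#CCCO[Si](C)(C)C(C)(C)C)C(C)C)cc1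
F5 | step 16 | (3Z)-3-[benzyl(dimethyl)silyl] analogue of iodide 29 | O[C@@H](C[C@](C)(O[Si](CC)(CC)CC)/C=C/C[C@H](C)CCl)[C@H]([C@H](O)/C=C(\[Si](C)(C)Cc1ccccc1)CCO[Si](C)(C)C(C)(C)C)C(C)C
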